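**Retrosynthetic overview**

1. Hypholomine B comes from a fully silylated 2,3-dihydrofuro[3,2-c]pyran-4-one by buffered fluoride cleavage, after thermodynamic equilibration of C3 to the 2,3-trans arrangement.
2. The dihydrofuran ring is opened at O1–C7a, leading back to an aryl ketone at C2; it is closed by asymmetric transfer hydrogenation under dynamic kinetic resolution, after which the new hydroxyl adds to C7a with loss of water.
3. Feature used: C3 is a methine between C3a of ring A, C6' of ring B and the C2 ketone, so it racemises readily; C7a is C4 of the 4-hydroxy-2-pyranone ring A, a ketone-type carbon in its pyran-2,4-dione tautomer.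
4. The ketone precursor is cut at C3–C3a: Pd-catalysed alpha-arylation of an aryl (ring B)-methyl ketone with the 3-bromo ring A pyranone.
5. Ring order: ring B is bought as triacetic acid lactone and acylated at its methyl group; ring A is built by acylketene cyclisation; the dihydrofuran ring closes last, in the key step.

Key step: step 10

Abbreviations: TBS = tert-butyldimethylsilyl, TBSO = tert-butyldimethylsilyloxy, MOM = methoxymethyl.

Remark (protecting groups): the aryl oxygens are carried as TBS ethers, not methyl ethers. In the closed product C2–O1 is a para-oxygenated benzylic ester of a vinylogous acid, which BBr3 would be expected to ionise, scrambling C2; silyl ethers are somewhat weaker donors and leave with buffered fluoride.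

Remark (assumption): the sense of induction of the ruthenium catalyst is taken from simple aryl alkyl ketones ((S,S) ligand giving the S carbinol). It would be checked on the isolated carbinol, and the (R,R) ligand used if the crowded ketone behaved the other way.

**Route**

Step 1
Reactants: 1 triacetic acid lactone (4-hydroxy-6-methyl-2H-pyran-2-one)
Product: 2 4-(methoxymethoxy)-6-methyl-2H-pyran-2-one
Conditions: MOMCl, iPr2NEt, CH2Cl2, 0 °C to rt
Reagents that add atoms: chloromethyl methyl ether, COCCl
Why: Williamson-type O-alkylation of the vinylogous acid with a hard alkoxymethyl chloride under amine base should go on O4 and give an acetal-type ether that tolerates the lithium amide, palladium and amine steps but leaves in dilute acid.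

Step 2
Reactants: 3 3,4-dihydroxybenzoic acid
Product: 5 3,4-bis(TBSO)benzoic acid, via silyl ester 4 (not isolated)
Conditions: TBSCl (3.3 equiv), imidazole, DMF, rt; then AcOH/THF/H2O, rt
Reagents that add atoms: tert-butyldimethylsilyl chloride, CC(C)(C)[Si](C)(C)Cl
Why: Imidazole-promoted exhaustive silylation followed by selective solvolysis of the silyl ester, which is far more labile than the two aryl silyl ethers.

Step 3
Reactants: 5 3,4-bis(TBSO)benzoic acid; 2 4-(methoxymethoxy)-6-methyl-2H-pyran-2-one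
Product: 7 1-[3,4-bis(TBSO)phenyl]-2-[4-(methoxymethoxy)-2-oxo-2H-pyran-6-yl]ethan-1-one, via acid chloride 6 (not isolated)
Conditions: (COCl)2, cat. DMF, CH2Cl2, 0 °C to rt, evaporate; 2 (2.2 equiv), LiN(SiMe3)2 (2.2 equiv), THF, −78 °C, then 6, −78 °C; AcOH
Reagents that add atoms: none
Why: Claisen-type C-acylation of the vinylogous lithium dienolate of 2 at its exocyclic carbon by the acid chloride, the second equivalent of dienolate taking up the more acidic product so that it is not acylated twice.

Step 4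
Reactants: 8 caffeic acid ((E)-3,4-dihydroxycinnamic acid)
Product: 10 (E)-3,4-bis(TBSO)cinnamic acid, via silyl ester 9 (not isolated)
Conditions: TBSCl (3.3 equiv), imidazole, DMF, rt; then AcOH/THF/H2O, rt
Reagents that add atoms: tert-butyldimethylsilyl chloride, CC(C)(C)[Si](C)(C)Cl
Why: The same silylation and selective silyl ester solvolysis as in step 2, which leaves the E alkene untouched.

Step 5
Reactants: 10 (E)-3,4-bis(TBSO)cinnamic acid; 11 2,2,6-trimethyl-4H-1,3-dioxin-4-one
Product: 13 6-[(E)-4-(3,4-bis(TBSO)phenyl)-2-oxobut-3-en-1-yl]-2,2-dimethyl-4H-1,3-dioxin-4-one, via acid chloride 12 (not isolated)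
Conditions: (COCl)2, cat. DMF, CH2Cl2, 0 °C to rt, evaporate; 11 (2.2 equiv), LiN(SiMe3)2 (2.2 equiv), THF, −78 °C, then 12, −78 °C; AcOH
Reagents that add atoms: none
Why: Gamma-C-acylation (vinylogous Claisen condensation) of the dioxinone lithium dienolate by the cinnamoyl chloride, again with a second equivalent of dienolate as the base for the product.

Step 6
Reactants: 13 6-[(E)-4-(3,4-bis(TBSO)phenyl)-2-oxobut-3-en-1-yl]-2,2-dimethyl-4H-1,3-dioxin-4-one
Product: 15 4-hydroxy-6-[(E)-3,4-bis(TBSO)styryl]-2H-pyran-2-one, via acylketene 14 (not isolated)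
Conditions: toluene, 110 °C
Reagents that add atoms: none
Why: Thermal retro-hetero-Diels–Alder loss of acetone gives the acylketene, which is captured by the enol oxygen of the 5-ketone in a six-membered lactonisation that forms ring A as the 4-hydroxy-2-pyranone.

Step 7
Reactants: 15 4-hydroxy-6-[(E)-3,4-bis(TBSO)styryl]-2H-pyran-2-one
Product: 16 3-bromo-4-hydroxy-6-[(E)-3,4-bis(TBSO)styryl]-2H-pyran-2-one
Conditions: NBS (1.0 equiv), CH2Cl2, 0 °C, dark
Reagents that add atoms: N-bromosuccinimide, O=C1CCC(=O)N1Br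
Why: Electrophilic bromination at C3, the enol carbon of the cyclic beta-keto lactone, which is far more nucleophilic than the styryl alkene or the silylated arene when one equivalent of NBS is used cold.

Step 8
Reactants: 16 3-bromo-4-hydroxy-6-[(E)-3,4-bis(TBSO)styryl]-2H-pyran-2-one
Product: 17 3-bromo-4-(methoxymethoxy)-6-[(E)-3,4-bis(TBSO)styryl]-2H-pyran-2-one
Conditions: MOMCl, iPr2NEt, CH2Cl2, 0 °C
Reagents that add atoms: chloromethyl methyl ether, COCCl
Why: The same O4-selective alkoxymethylation as in step 1 (any 2-alkoxy-4-pyranone isomer would be removed by chromatography), which blocks the ring A oxygen so that the later ketone cannot close to an aromatic furan before it is reduced.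

Step 9
Reactants: 7 1-[3,4-bis(TBSO)phenyl]-2-[4-(methoxymethoxy)-2-oxo-2H-pyran-6-yl]ethan-1-one; 17 3-bromo-4-(methoxymethoxy)-6-[(E)-3,4-bis(TBSO)styryl]-2H-pyran-2-one
Product: 18 1-[3,4-bis(TBSO)phenyl]-2-[4-(methoxymethoxy)-2-oxo-2H-pyran-6-yl]-2-[4-(methoxymethoxy)-6-((E)-3,4-bis(TBSO)styryl)-2-oxo-2H-pyran-3-yl]ethan-1-one (racemic, racemising at the methine)
Conditions: Pd(OAc)2 (5 mol %), XPhos (2-dicyclohexylphosphino-2',4',6'-triisopropylbiphenyl, 10 mol %), K3PO4 (3 equiv), toluene, 80 °C
Reagents that add atoms: none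
Why: Palladium-catalysed alpha-arylation of a ketone (Buchwald–Hartwig–Miura type), in which Pd(OAc)2 (divalent palladium) is reduced in the flask to zerovalent palladium that inserts into the C3–Br bond of 17, K3PO4 suffices to deprotonate the doubly activated methylene of 7, and the bulky biarylphosphine should force reductive elimination to the crowded methine, whose new stereocentre (the later C3) is formed racemic and stays labile.

Step 10
Reactants: 18 1-[3,4-bis(TBSO)phenyl]-2-[4-(methoxymethoxy)-2-oxo-2H-pyran-6-yl]-2-[4-(methoxymethoxy)-6-((E)-3,4-bis(TBSO)styryl)-2-oxo-2H-pyran-3-yl]ethan-1-one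
Product: 21 (2S,3S)-2-[3,4-bis(TBSO)phenyl]-6-[(E)-3,4-bis(TBSO)styryl]-3-(4-hydroxy-2-oxo-2H-pyran-6-yl)-2,3-dihydro-4H-furo[3,2-c]pyran-4-one (tetra-O-TBS hypholomine B), via carbinol 19 (not isolated), via triol 20 (not isolated)
Conditions: RuCl(p-cymene)[(S,S)-TsDPEN] (2 mol %), HCO2H/NEt3 (2:3), CH2Cl2, 30 °C; then HCl in MeOH (to pH about 1), 0 °C to rt
Reagents that add atoms: none
Why: In the amine-rich formate medium the methine of 18 (acidified by the C2 ketone, by C3a of ring A and by the vinylogous ester of ring B) racemises through its enol(ate), while the ruthenium hydride formed from formate on the divalent ruthenium complex passes hydride and the NH proton to the C2 carbonyl through the outer-sphere six-membered transition state; the closest known reaction type is the Noyori–Ikariya asymmetric transfer hydrogenation with dynamic kinetic resolution of alpha-substituted aryl ketones, followed by the known acid cyclodehydration of 3-(2-hydroxyalkyl)-4-hydroxy-2-pyranones. Methanolic HCl then removes both MOM groups, the C2 hydroxyl adds to C7a, the ketone-type carbonyl of the pyran-2,4-dione tautomer of ring A, in a 5-exo-trig closure, and the hemiketal loses water to restore the 2-pyranone, so that O1–C7a and the dihydrofuran ring are formed with the C2–O bond intact. C2 is set by the catalyst: with the ketone aryl group in the CH/π site under the p-cymene ligand, as for acetophenone, the (S,S) ligand should deliver hydride to the Re face and give 2S. C3 is set by the dynamic resolution, in which the matched Felkin-type pairing (the doubly ortho-substituted ring A anti to the incoming hydride) should favour the (1S,2S) carbinol 19, which closes with both centres untouched to the 2,3-trans product, and step 11 stands behind this centre as a thermodynamic safeguard. The step needs C=O over C=C selectivity (secured by the polar outer-sphere hydride transfer, which leaves the styryl and pyranone double bonds alone) and a ring A oxygen that stays blocked until the ketone is consumed (secured by the amine-rich medium, since a free 4-hydroxyl would condense with the ketone to an aromatic furan). It also needs attack at C7a and not at the lactone carbonyl C4 (favoured by the more electrophilic ketone-type carbon and the more stable 2-pyranone product) and a benzylic C2–O bond that does not ionise, for which the acid is kept dilute, cold and brief and the aryl oxygens are silyl and not methyl ethers.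

Step 11
Reactants: 21 (2S,3S)-tetra-O-TBS hypholomine B
Product: 22 (2S,3S)-2-[3,4-bis(TBSO)phenyl]-6-[(E)-3,4-bis(TBSO)styryl]-3-[4-(TBSO)-2-oxo-2H-pyran-6-yl]-2,3-dihydro-4H-furo[3,2-c]pyran-4-one (penta-O-TBS hypholomine B; used crude after evaporation and trituration)
Conditions: TBSCl (1.1 equiv), DBU (1.3 equiv), anhydrous CH2Cl2, 0 °C to rt, brief
Reagents that add atoms: tert-butyldimethylsilyl chloride, CC(C)(C)[Si](C)(C)Cl
Why: Silylation of the ring B hydroxyl restores its vinylogous-ester character, so that the small excess of amidine base can reversibly deprotonate C3 (base-mediated cis-to-trans epimerisation of the kind known for 3-acyl-2-aryl-2,3-dihydrobenzofurans), which should bring any cis material carried over from step 10 to the more stable 2,3-trans isomer with the C2 aryl group and ring B on opposite faces, while C2 bears no acidic hydrogen and keeps its configuration.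

Step 12
Reactants: 22 penta-O-TBS hypholomine B
Product: 23 hypholomine B, (2S,3S)-2-(3,4-dihydroxyphenyl)-6-[(E)-3,4-dihydroxystyryl]-3-(4-hydroxy-2-oxo-2H-pyran-6-yl)-2,3-dihydro-4H-furo[3,2-c]pyran-4-one
Conditions: HF·pyridine, pyridine, THF, 0 °C to rt; work-up without base
Reagents that add atoms: none
Why: Fluoride-mediated desilylation of the four aryl silyl ethers and the silyl vinylogous ester under buffered, weakly acidic conditions, in which no phenoxide is formed (no quinone methide opening of the C2–O1 bond) and no Lewis acid is present to ionise it, so that both stereocentres should survive.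

**Compound list**

1 | triacetic acid lactone (4-hydroxy-6-methyl-2H-pyran-2-one) | Cc1cc(O)cc(=O)o1 | starting material
2 | 4-(methoxymethoxy)-6-methyl-2H-pyran-2-one | COCOc1cc(=O)oc(C)c1 | intermediate
3 | 3,4-dihydroxybenzoic acid | OC(=O)c1ccc(O)c(O)c1 | starting material
4 | tert-butyldimethylsilyl 3,4-bis(TBSO)benzoate | CC(C)(C)[Si](C)(C)OC(=O)c1ccc(O[Si](C)(C)C(C)(C)C)c(O[Si](C)(C)C(C)(C)C)c1 | intermediate
5 | 3,4-bis(TBSO)benzoic acid | OC(=O)c1ccc(O[Si](C)(C)C(C)(C)C)c(O[Si](C)(C)C(C)(C)C)c1 | intermediate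
6 | 3,4-bis(TBSO)benzoyl chloride | ClC(=O)c1ccc(O[Si](C)(C)C(C)(C)C)c(O[Si](C)(C)C(C)(C)C)c1 | intermediate
7 | 1-[3,4-bis(TBSO)phenyl]-2-[4-(methoxymethoxy)-2-oxo-2H-pyran-6-yl]ethan-1-one | COCOc1cc(=O)oc(CC(=O)c2ccc(O[Si](C)(C)C(C)(C)C)c(O[Si](C)(C)C(C)(C)C)c2)c1 | intermediate
8 | caffeic acid ((E)-3,4-dihydroxycinnamic acid) | OC(=O)/C=C/c1ccc(O)c(O)c1 | starting material
9 | tert-butyldimethylsilyl (E)-3,4-bis(TBSO)cinnamate | CC(C)(C)[Si](C)(C)OC(=O)/C=C/c1ccc(O[Si](C)(C)C(C)(C)C)c(O[Si](C)(C)C(C)(C)C)c1 | intermediate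
10 | (E)-3,4-bis(TBSO)cinnamic acid | OC(=O)/C=C/c1ccc(O[Si](C)(C)C(C)(C)C)c(O[Si](C)(C)C(C)(C)C)c1 | intermediate
11 | 2,2,6-trimethyl-4H-1,3-dioxin-4-one | CC1=CC(=O)OC(C)(C)O1 | starting material
12 | (E)-3,4-bis(TBSO)cinnamoyl chloride | ClC(=O)/C=C/c1ccc(O[Si](C)(C)C(C)(C)C)c(O[Si](C)(C)C(C)(C)C)c1 | intermediate
13 | 6-[(E)-4-(3,4-bis(TBSO)phenyl)-2-oxobut-3-en-1-yl]-2,2-dimethyl-4H-1,3-dioxin-4-one | CC1(C)OC(=O)C=C(CC(=O)/C=C/c2ccc(O[Si](C)(C)C(C)(C)C)c(O[Si](C)(C)C(C)(C)C)c2)O1 | intermediate
14 | (6E)-7-[3,4-bis(TBSO)phenyl]-3,5-dioxohepta-1,6-dien-1-one (acylketene) | O=C=CC(=O)CC(=O)/C=C/c1ccc(O[Si](C)(C)C(C)(C)C)c(O[Si](C)(C)C(C)(C)C)c1 | intermediate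
15 | 4-hydroxy-6-[(E)-3,4-bis(TBSO)styryl]-2H-pyran-2-one | O=c1cc(O)cc(/C=C/c2ccc(O[Si](C)(C)C(C)(C)C)c(O[Si](C)(C)C(C)(C)C)c2)o1 | intermediate
16 | 3-bromo-4-hydroxy-6-[(E)-3,4-bis(TBSO)styryl]-2H-pyran-2-one | O=c1oc(/C=C/c2ccc(O[Si](C)(C)C(C)(C)C)c(O[Si](C)(C)C(C)(C)C)c2)cc(O)c1Br | intermediate
17 | 3-bromo-4-(methoxymethoxy)-6-[(E)-3,4-bis(TBSO)styryl]-2H-pyran-2-one | COCOc1cc(/C=C/c2ccc(O[Si](C)(C)C(C)(C)C)c(O[Si](C)(C)C(C)(C)C)c2)oc(=O)c1Br | intermediate
18 | 1-[3,4-bis(TBSO)phenyl]-2-[4-(methoxymethoxy)-2-oxo-2H-pyran-6-yl]-2-[4-(methoxymethoxy)-6-((E)-3,4-bis(TBSO)styryl)-2-oxo-2H-pyran-3-yl]ethan-1-one (racemic) | COCOc1cc(=O)oc(c1)C(C(=O)c1ccc(O[Si](C)(C)C(C)(C)C)c(O[Si](C)(C)C(C)(C)C)c1)c1c(OCOC)cc(/C=C/c2ccc(O[Si](C)(C)C(C)(C)C)c(O[Si](C)(C)C(C)(C)C)c2)oc1=O | intermediate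
19 | (1S,2S)-1-[3,4-bis(TBSO)phenyl]-2-[4-(methoxymethoxy)-2-oxo-2H-pyran-6-yl]-2-[4-(methoxymethoxy)-6-((E)-3,4-bis(TBSO)styryl)-2-oxo-2H-pyran-3-yl]ethan-1-ol | COCOc1cc(=O)oc(c1)[C@H]([C@H](O)c1ccc(O[Si](C)(C)C(C)(C)C)c(O[Si](C)(C)C(C)(C)C)c1)c1c(OCOC)cc(/C=C/c2ccc(O[Si](C)(C)C(C)(C)C)c(O[Si](C)(C)C(C)(C)C)c2)oc1=O | intermediate
20 | (1S,2S)-1-[3,4-bis(TBSO)phenyl]-2-(4-hydroxy-2-oxo-2H-pyran-6-yl)-2-[4-hydroxy-6-((E)-3,4-bis(TBSO)styryl)-2-oxo-2H-pyran-3-yl]ethan-1-ol | Oc1cc(=O)oc(c1)[C@H]([C@H](O)c1ccc(O[Si](C)(C)C(C)(C)C)c(O[Si](C)(C)C(C)(C)C)c1)c1c(O)cc(/C=C/c2ccc(O[Si](C)(C)C(C)(C)C)c(O[Si](C)(C)C(C)(C)C)c2)oc1=O | intermediate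
21 | (2S,3S)-tetra-O-TBS hypholomine B (ring B hydroxyl free) | O=c1cc(O)cc([C@H]2c3c(cc(/C=C/c4ccc(O[Si](C)(C)C(C)(C)C)c(O[Si](C)(C)C(C)(C)C)c4)oc3=O)O[C@@H]2c2ccc(O[Si](C)(C)C(C)(C)C)c(O[Si](C)(C)C(C)(C)C)c2)o1 | intermediate
22 | (2S,3S)-penta-O-TBS hypholomine B | O=c1cc(O[Si](C)(C)C(C)(C)C)cc([C@H]2c3c(cc(/C=C/c4ccc(O[Si](C)(C)C(C)(C)C)c(O[Si](C)(C)C(C)(C)C)c4)oc3=O)O[C@@H]2c2ccc(O[Si](C)(C)C(C)(C)C)c(O[Si](C)(C)C(C)(C)C)c2)o1 | intermediate
23 | hypholomine B, (2S,3S) | O=c1cc(O)cc([C@H]2c3c(cc(/C=C/c4ccc(O)c(O)c4)oc3=O)O[C@@H]2c2ccc(O)c(O)c2)o1 | target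

**Step count**

Total: 12 steps. Longest linear sequence: 9 steps (caffeic acid 8 to 23, steps 4 to 12).

**Steps most likely to fail, with fallbacks**

Step 10. Three processes are at risk. Hydride transfer to the crowded, strongly CH-acidic ketone may be slow or weakly face-selective. The ring A MOM group may be lost before reduction, after which the freed 4-hydroxyl condenses with the ketone to an aromatic furan. The benzylic carbinol may ionise during the protic acid stage and erode the configuration at C2. The fallback sets out from 18 and comes back at 22; it replaces the one-flask dynamic process by a reagent-controlled, stepwise sequence that needs neither racemisation nor protic acid. Corey–Bakshi–Shibata reduction of 18 with 2-methyl-CBS-oxazaborolidine of the appropriate handedness and catecholborane (toluene, −78 °C) should reduce both ketone enantiomers to 1S carbinols, isolated as 19 and its epimer at the methine, the (1S,2R)-carbinol F1. MgBr2·OEt2 in CH2Cl2/Et2O, the aprotic cleavage known for methoxymethyl esters, should unmask both pyranone oxygens to give 20 and its epimer, the (1S,2R)-triol F2. Catalytic pyridinium p-toluenesulfonate over molecular sieves in toluene at 40 °C should then effect the same hemiketal closure and dehydration, giving 21 from 20 and, from F2, the cis isomer (2S,3R)-tetra-O-TBS 3-epi-hypholomine B F3. The mixture is taken through the conditions of step 11, in which 21 is silylated to 22, and F3 is silylated to (2S,3R)-penta-O-TBS 3-epi-hypholomine B F4, which should epimerise at C3 to 22.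

Step 9. Oxidative addition into the doubly ortho-substituted C3–Br bond should be easy, but C–C reductive elimination from a stabilised, hindered enolate may be slow. Hydrodebromination of 17, Heck-type attack on a styryl group or base-induced loss of aryl silyl groups could then take over. The fallback sets out from 2, 15 and 6 and comes back at 18; it makes the C3–C3a bond by organocatalytic reductive alkylation, not cross-coupling, and adds the aroyl group last, so steps 7 and 8 are not needed. Riley oxidation of 2 (SeO2, 1,4-dioxane, 100 °C) should give 4-(methoxymethoxy)-2-oxo-2H-pyran-6-carbaldehyde F5. Three-component reductive alkylation of 15 with F5 and Hantzsch ester (cat. L-proline, CH2Cl2, rt; Knoevenagel condensation, then transfer hydrogenation of the alkylidene) should give the bis(pyranonyl)methane F6. MOMCl/iPr2NEt should give its ring A methoxymethyl ether F7. Deprotonation of the bridging methylene (LiN(SiMe3)2, 2.2 equiv, THF, −78 °C) and C-acylation with acid chloride 6 should give 18.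

Step 11. The C3 carbanion has the ring oxygen O1 in the beta position, so base may open the dihydrofuran by beta-elimination (retro-oxa-Michael) and not only epimerise C3. This is a retro-5-endo-trig process and should be slow, but reclosure of the opened alkene would racemise C2. The base may also strip aryl silyl groups. The fallback sets out from 18 and comes back at 23; C3 is then not equilibrated after ring closure but selected before it. Step 10 is stopped before the acid stage and carbinol 19 is separated by chromatography from any (1S,2R)-carbinol F1. Only 19 is closed with methanolic HCl, through 20, to 21. F1 is oxidised with Dess–Martin periodinane (CH2Cl2, rt) back to the racemising ketone 18 and resubmitted. The 21 obtained in this way should contain no cis isomer and is taken without base treatment into the conditions of step 12, where HF·pyridine removes its four silyl groups to give 23.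

**Further compounds**

F1 | step 10 | (1S,2R)-1-[3,4-bis(TBSO)phenyl]-2-[4-(methoxymethoxy)-2-oxo-2H-pyran-6-yl]-2-[4-(methoxymethoxy)-6-((E)-3,4-bis(TBSO)styryl)-2-oxo-2H-pyran-3-yl]ethan-1-ol | COCOc1cc(=O)oc(c1)[C@@H]([C@H](O)c1ccc(O[Si](C)(C)C(C)(C)C)c(O[Si](C)(C)C(C)(C)C)c1)c1c(OCOC)cc(/C=C/c2ccc(O[Si](C)(C)C(C)(C)C)c(O[Si](C)(C)C(C)(C)C)c2)oc1=O
F2 | step 10 | (1S,2R)-1-[3,4-bis(TBSO)phenyl]-2-(4-hydroxy-2-oxo-2H-pyran-6-yl)-2-[4-hydroxy-6-((E)-3,4-bis(TBSO)styryl)-2-oxo-2H-pyran-3-yl]ethan-1-ol | Oc1cc(=O)oc(c1)[C@@H]([C@H](O)c1ccc(O[Si](C)(C)C(C)(C)C)c(O[Si](C)(C)C(C)(C)C)c1)c1c(O)cc(/C=C/c2ccc(O[Si](C)(C)C(C)(C)C)c(O[Si](C)(C)C(C)(C)C)c2)oc1=O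
F3 | step 10 | (2S,3R)-tetra-O-TBS 3-epi-hypholomine B (ring B hydroxyl free) | O=c1cc(O)cc([C@@H]2c3c(cc(/C=C/c4ccc(O[Si](C)(C)C(C)(C)C)c(O[Si](C)(C)C(C)(C)C)c4)oc3=O)O[C@@H]2c2ccc(O[Si](C)(C)C(C)(C)C)c(O[Si](C)(C)C(C)(C)C)c2)o1
F4 | step 10 | (2S,3R)-penta-O-TBS 3-epi-hypholomine B | O=c1cc(O[Si](C)(C)C(C)(C)C)cc([C@@H]2c3c(cc(/C=C/c4ccc(O[Si](C)(C)C(C)(C)C)c(O[Si](C)(C)C(C)(C)C)c4)oc3=O)O[C@@H]2c2ccc(O[Si](C)(C)C(C)(C)C)c(O[Si](C)(C)C(C)(C)C)c2)o1
F5 | step 9 | 4-(methoxymethoxy)-2-oxo-2H-pyran-6-carbaldehyde | COCOc1cc(=O)oc(C=O)c1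
F6 | step 9 | 4-hydroxy-3-{[4-(methoxymethoxy)-2-oxo-2H-pyran-6-yl]methyl}-6-[(E)-3,4-bis(TBSO)styryl]-2H-pyran-2-one | COCOc1cc(=O)oc(Cc2c(O)cc(/C=C/c3ccc(O[Si](C)(C)C(C)(C)C)c(O[Si](C)(C)C(C)(C)C)c3)oc2=O)c1
F7 | step 9 | 4-(methoxymethoxy)-3-{[4-(methoxymethoxy)-2-oxo-2H-pyran-6-yl]methyl}-6-[(E)-3,4-bis(TBSO)styryl]-2H-pyran-2-one | COCOc1cc(=O)oc(Cc2c(OCOC)cc(/C=C/c3ccc(O[Si](C)(C)C(C)(C)C)c(O[Si](C)(C)C(C)(C)C)c3)oc2=O)c1
F0 | step 11 | none | none
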